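**Retrosynthetic overview**
- The target comes from its C5 dimethyl ketal by a final hydrolysis.
- The ten-membered ring (formed last) and the trans-fused α-methylene lactone arise together by C3a–C4 bond formation: a chromium-catalysed intramolecular allylation of a C4 aldehyde by an α-(bromomethyl)butenolide.
- The butenolide (first ring formed) comes from ring-closing metathesis of a C11a 2-(bromomethyl)acrylate; the C11 ester comes from a Yamaguchi coupling with (2E)-3-methylpent-2-enoic acid.
- The C8–C9 bond comes from copper-catalysed opening of a C9–C11a epoxy alcohol fragment by a C4–C8 Grignard fragment.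
- The bromo ketal fragment comes from α-methylene-γ-butyrolactone (asymmetric hydrogenation sets C6); the epoxy alcohol comes from methacrolein (alkoxyallylboration sets C11 and C11a, directed epoxidation sets C10).

Assumption: locants follow cyclodeca[b]furan numbering of the target (O1, C2 lactone carbonyl, C3 methylidene carbon, C3a, C4 carbinol, C5 ketone, C6, C7–C9 methylenes, C10 tertiary carbinol, C11 ester carbon, C11a lactone O–CH); the SMILES is read as 3aS,4S,6S,10R,11S,11aR with a (2E) side chain.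

**Step 1**
Reactants: 1 3-methylideneoxolan-2-one (α-methylene-γ-butyrolactone)
Product: 2 (3S)-3-methyloxolan-2-one
Conditions: H2 (100 atm), Ru(OAc)2[(R)-BINAP] (0.5 mol %), CH2Cl2, 50 °C
Reagents that add atoms: none
Why: Noyori-type asymmetric hydrogenation of the exocyclic enoate, with the lactone carbonyl chelating ruthenium and the BINAP hand fixing the face of hydrogen delivery, sets C6 as S (the ligand hand is confirmed on the first run by the rotation of this known lactone).

**Step 2**
Reactants: 2 (3S)-3-methyloxolan-2-one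
Product: 3 (3S)-5-hydroxy-1-(methoxymethoxy)-3-methylpentan-2-one
Conditions: Bu3SnCH2OMOM, n-BuLi, THF, −78 °C; then 2, −78 °C; AcOH quench at −78 °C
Reagents that add atoms: tributyl[(methoxymethoxy)methyl]stannane, CCCC[Sn](CCCC)(CCCC)COCOC
Why: Tin–lithium exchange gives the alkoxymethyllithium, and its addition to the lactone (acyl substitution by an organolithium) stops at the lithium hemiketalate at −78 °C, so the hydroxy ketone forms without double addition or enolisation at C6.

**Step 3**
Reactants: 3 (3S)-5-hydroxy-1-(methoxymethoxy)-3-methylpentan-2-one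
Product: 4 (3S)-5-bromo-1-(methoxymethoxy)-3-methylpentan-2-one
Conditions: CBr4, PPh3, CH2Cl2, 0 °C
Reagents that add atoms: carbon tetrabromide, BrC(Br)(Br)Br
Why: The Appel reaction converts the primary alcohol (open-chain form of the hydroxy ketone) into the bromide under neutral conditions that leave the MOM ether and the C6 stereocentre alone.

**Step 4**
Reactants: 4 (3S)-5-bromo-1-(methoxymethoxy)-3-methylpentan-2-one
Product: 5 (3S)-5-bromo-2,2-dimethoxy-1-(methoxymethoxy)-3-methylpentane
Conditions: HC(OMe)3, MeOH, PPTS (10 mol %), 40 °C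
Reagents that add atoms: trimethyl orthoformate, COC(OC)OC
Why: Orthoformate-driven acid-catalysed ketalisation masks the ketone for the Grignard chemistry, and the weak acid PPTS keeps the MOM ether and avoids enolisation at C6.

**Step 5**
Reactants: 6 prop-2-en-1-ol
Product: 7 3-(methoxymethoxy)prop-1-ene
Conditions: MOMCl, i-Pr2NEt, CH2Cl2, 0 °C to rt
Reagents that add atoms: chloromethyl methyl ether, COCCl
Why: Standard O-alkylation (MOM protection) gives the allyl ether needed for the alkoxyallylboration.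

**Step 6**
Reactants: 7 3-(methoxymethoxy)prop-1-ene; 8 2-methylprop-2-enal (methacrolein)
Product: 11 (3R,4R)-4-(methoxymethoxy)-2-methylhexa-1,5-dien-3-ol, via (Z)-3-(methoxymethoxy)allyllithium 9 (not isolated), via B-[(Z)-3-(methoxymethoxy)allyl]diisopinocampheylborane 10 (not isolated)
Conditions: s-BuLi, THF, −78 °C; (−)-Ipc2BOMe; BF3·OEt2; then 8, −78 °C; NaOH, H2O2, 0 °C to rt
Reagents that add atoms: none
Why: Brown alkoxyallylboration through a chair Zimmerman–Traxler transition state: the Z-γ-alkoxyallyl geometry gives the syn C11/C11a relationship, and the isopinocampheyl groups derived from (+)-α-pinene direct attack to the Si face of the aldehyde, setting both centres.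

**Step 7**
Reactants: 11 (3R,4R)-4-(methoxymethoxy)-2-methylhexa-1,5-dien-3-ol
Product: 12 (1S,2R)-2-(methoxymethoxy)-1-[(2R)-2-methyloxiran-2-yl]but-3-en-1-ol
Conditions: VO(acac)2 (2 mol %), t-BuOOH, CH2Cl2, 0 °C
Reagents that add atoms: tert-butyl hydroperoxide, CC(C)(C)OO
Why: Hydroxyl-directed vanadium-catalysed epoxidation delivers oxygen only to the adjacent 1,1-disubstituted alkene, and A(1,2) strain between the alkene methyl and the carbinol substituent favours the erythro epoxy alcohol, which sets C10 as R.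

**Step 8**
Reactants: 5 (3S)-5-bromo-2,2-dimethoxy-1-(methoxymethoxy)-3-methylpentane; 12 (1S,2R)-2-(methoxymethoxy)-1-[(2R)-2-methyloxiran-2-yl]but-3-en-1-ol
Product: 14 (3S,7R,8S,9R)-2,2-dimethoxy-1,9-bis(methoxymethoxy)-3,7-dimethylundec-10-ene-7,8-diol, via [(3S)-4,4-dimethoxy-5-(methoxymethoxy)-3-methylpentyl]magnesium bromide 13 (not isolated)
Conditions: 5, Mg, THF, 45 °C; 12, i-PrMgCl (1.0 equiv), THF, −40 °C; then 13 (1.4 equiv), CuI (15 mol %), −40 to 0 °C
Reagents that add atoms: none
Why: Copper-catalysed Grignard opening of the 2,2-disubstituted epoxide occurs by SN2 attack at the unhindered CH2 terminus, forming the C8–C9 bond and leaving the C10 configuration untouched while the carbinol sits as its magnesium alkoxide.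

**Step 9**
Reactants: 15 ethyl but-2-ynoate
Product: 17 ethyl (2E)-3-methylpent-2-enoate, via alkenylcopper adduct 16 (not isolated)
Conditions: EtMgBr, CuBr·SMe2, THF, −78 °C; then 15, −78 °C; MeOH quench at −78 °C
Reagents that add atoms: ethylmagnesium bromide, CC[Mg]Br
Why: Syn carbocupration of the ynoate followed by protonation with retention at −78 °C places ethyl trans to the ester, giving the E-alkene only.

**Step 10**
Reactants: 17 ethyl (2E)-3-methylpent-2-enoate
Product: 18 (2E)-3-methylpent-2-enoic acid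
Conditions: LiOH·H2O, THF/MeOH/H2O, rt; then 1 M HCl
Reagents that add atoms: lithium hydroxide, [Li+].[OH-]
Why: Mild saponification gives the acid without touching the trisubstituted alkene geometry.

**Step 11**
Reactants: 14 (3S,7R,8S,9R)-2,2-dimethoxy-1,9-bis(methoxymethoxy)-3,7-dimethylundec-10-ene-7,8-diol; 18 (2E)-3-methylpent-2-enoic acid
Product: 20 (3S,7R,8S,9R)-7-hydroxy-2,2-dimethoxy-1,9-bis(methoxymethoxy)-3,7-dimethylundec-10-en-8-yl (2E)-3-methylpent-2-enoate, via mixed anhydride 19 (not isolated)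
Conditions: 18, 2,4,6-Cl3C6H2COCl, Et3N, THF, rt; then 14, DMAP, toluene, 40 °C
Reagents that add atoms: none
Why: Yamaguchi esterification acylates the secondary C11 hydroxyl while the tertiary C10 hydroxyl is too hindered, and the mixed-anhydride route avoids the ketene pathway that would deconjugate the enoate.

**Step 12**
Reactants: 20 (3S,7R,8S,9R)-7-hydroxy-2,2-dimethoxy-1,9-bis(methoxymethoxy)-3,7-dimethylundec-10-en-8-yl (2E)-3-methylpent-2-enoate
Product: 21 (3S,7R,8S,9R)-1,7,9-trihydroxy-2,2-dimethoxy-3,7-dimethylundec-10-en-8-yl (2E)-3-methylpent-2-enoate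
Conditions: conc. HCl (cat.), MeOH, 35 °C
Reagents that add atoms: none
Why: Acid-catalysed acetal methanolysis removes both MOM ethers, while in methanol the dimethyl ketal only exchanges with solvent and survives, and acid-catalysed acyl migration of the hindered enoate is slow.

**Step 13**
Reactants: 21 (3S,7R,8S,9R)-1,7,9-trihydroxy-2,2-dimethoxy-3,7-dimethylundec-10-en-8-yl (2E)-3-methylpent-2-enoate
Product: 22 (3S,7R,8S,9R)-7,9-dihydroxy-2,2-dimethoxy-3,7-dimethyl-1-oxoundec-10-en-8-yl (2E)-3-methylpent-2-enoate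
Conditions: TEMPO (10 mol %), PhI(OAc)2, CH2Cl2, rt
Reagents that add atoms: none
Why: The oxoammonium (TEMPO/PhI(OAc)2) oxidation is strongly selective for the primary alcohol over the hindered secondary and tertiary ones and stops at the non-enolisable aldehyde in the absence of water.

**Step 14**
Reactants: 23 2-(bromomethyl)prop-2-enoic acid
Product: 24 2-(bromomethyl)prop-2-enoyl chloride
Conditions: (COCl)2, DMF (cat.), CH2Cl2, 0 °C to rt
Reagents that add atoms: oxalyl chloride, ClC(=O)C(=O)Cl
Why: Vilsmeier-catalysed acid chloride formation proceeds under conditions that leave the allylic bromide intact.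

**Step 15**
Reactants: 22 (3S,7R,8S,9R)-7,9-dihydroxy-2,2-dimethoxy-3,7-dimethyl-1-oxoundec-10-en-8-yl (2E)-3-methylpent-2-enoate; 24 2-(bromomethyl)prop-2-enoyl chloride
Product: 25 (3S,7R,8S,9R)-9-{[2-(bromomethyl)prop-2-enoyl]oxy}-7-hydroxy-2,2-dimethoxy-3,7-dimethyl-1-oxoundec-10-en-8-yl (2E)-3-methylpent-2-enoate
Conditions: 24, 2,6-lutidine, CH2Cl2, −20 to 0 °C
Reagents that add atoms: none
Why: Acylation with the acid chloride esterifies the only reactive (secondary allylic, C11a) hydroxyl, and the non-nucleophilic base avoids SN2′ attack on the allylic bromide.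

**Step 16**
Reactants: 25 (3S,7R,8S,9R)-9-{[2-(bromomethyl)prop-2-enoyl]oxy}-7-hydroxy-2,2-dimethoxy-3,7-dimethyl-1-oxoundec-10-en-8-yl (2E)-3-methylpent-2-enoate
Product: 26 (1S,2R,6S)-1-[(2R)-4-(bromomethyl)-5-oxo-2,5-dihydrofuran-2-yl]-2-hydroxy-7,7-dimethoxy-2,6-dimethyl-8-oxooctyl (2E)-3-methylpent-2-enoate
Conditions: second-generation Hoveyda–Grubbs catalyst (10 mol %), toluene (0.005 M), 80 °C
Reagents that add atoms: none
Why: Ring-closing metathesis starts at the monosubstituted vinyl group and closes onto the 1,1-disubstituted acrylate to give the butenolide with loss of ethene, while the trisubstituted enoate, the aldehyde and the allylic bromide are inert to the ruthenium carbene.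

**Step 17**
Reactants: 26 (1S,2R,6S)-1-[(2R)-4-(bromomethyl)-5-oxo-2,5-dihydrofuran-2-yl]-2-hydroxy-7,7-dimethoxy-2,6-dimethyl-8-oxooctyl (2E)-3-methylpent-2-enoate
Product: 28 (3aS,4S,6S,10R,11S,11aR)-4,10-dihydroxy-5,5-dimethoxy-6,10-dimethyl-3-methylidene-2-oxododecahydrocyclodeca[b]furan-11-yl (2E)-3-methylpent-2-enoate, via C4 trimethylsilyl ether 27 (not isolated)
Conditions: CrCl2 (15 mol %), (S,S)-1,8-bis(4-isopropyl-4,5-dihydrooxazol-2-yl)-3,6-diphenylcarbazole (17 mol %), i-Pr2NEt (30 mol %), Mn powder, TMSCl, THF, rt, 26 added over 12 h (final 0.002 M); then 10 % aq. citric acid, THF, 0 °C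
Reagents that add atoms: none
Why: Proposed new method: a chromium-catalysed, ligand-controlled intramolecular allylation by an α-(bromomethyl)butenolide, in which divalent chromium (regenerated by Mn, with TMSCl releasing the trivalent chromium alkoxide as its silyl ether) inserts into the allylic C–Br bond to give an allylchromium bound at the exocyclic CH2, which adds to the chromium-bound aldehyde through a closed six-membered chair at the ring β-carbon, so that one event forms the C3a–C4 bond, closes the ten-membered ring and shifts the double bond to the exocyclic methylene; the butenolide locks the allyl unit in the E-like geometry (C11a trans to CH2–Cr), so the chair gives the anti C3a/C4 relationship (4S), the trans ring fusion (3aS) is expected as the less strained closure with the C11 acyloxy group shielding the other face, the tridentate chiral ligand reinforces the aldehyde face, and fast silylation keeps the C4 alkoxide from translactonising; closest known reactions are the intermolecular zinc- or chromium-mediated allylation of aldehydes with 3-(bromomethyl)furan-2(5H)-ones, chromium-catalysed asymmetric 2-(alkoxycarbonyl)allylation, and stoichiometric Nozaki–Hiyama or Barbier closures of ten-membered germacranolide rings from 2-(bromomethyl)acrylates.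

**Step 18**
Reactants: 28 (3aS,4S,6S,10R,11S,11aR)-4,10-dihydroxy-5,5-dimethoxy-6,10-dimethyl-3-methylidene-2-oxododecahydrocyclodeca[b]furan-11-yl (2E)-3-methylpent-2-enoate
Product: 29 (3aS,4S,6S,10R,11S,11aR)-4,10-dihydroxy-6,10-dimethyl-3-methylidene-2,5-dioxododecahydrocyclodeca[b]furan-11-yl (2E)-3-methylpent-2-enoate (target)
Conditions: 1 M HCl, THF, rt
Reagents that add atoms: water, O
Why: Mild acid hydrolysis of the dimethyl ketal releases the C5 ketone, and the α-methylene lactone, the enoate ester and the tertiary alcohol tolerate dilute acid at room temperature without epimerising C6.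

**Compound list**
1 | 3-methylideneoxolan-2-one | C=C1CCOC1=O | starting material
2 | (3S)-3-methyloxolan-2-one | O=C1[C@@H](C)CCO1 | intermediate
3 | (3S)-5-hydroxy-1-(methoxymethoxy)-3-methylpentan-2-one | COCOCC(=O)[C@@H](C)CCO | intermediate
4 | (3S)-5-bromo-1-(methoxymethoxy)-3-methylpentan-2-one | COCOCC(=O)[C@@H](C)CCBr | intermediate
5 | (3S)-5-bromo-2,2-dimethoxy-1-(methoxymethoxy)-3-methylpentane | COCOCC(OC)(OC)[C@@H](C)CCBr | intermediate
6 | prop-2-en-1-ol | C=CCO | starting material
7 | 3-(methoxymethoxy)prop-1-ene | C=CCOCOC | intermediate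
8 | 2-methylprop-2-enal | CC(=C)C=O | starting material
9 | [(Z)-3-(methoxymethoxy)prop-2-en-1-yl]lithium | [Li]C/C=C\OCOC | intermediate
10 | B-[(Z)-3-(methoxymethoxy)prop-2-en-1-yl]diisopinocampheylborane (isopinocampheyl groups from (+)-α-pinene) | COCO/C=C\CB([C@@H]1C[C@@H]2C[C@H]([C@H]1C)C2(C)C)[C@@H]1C[C@@H]2C[C@H]([C@H]1C)C2(C)C | intermediate
11 | (3R,4R)-4-(methoxymethoxy)-2-methylhexa-1,5-dien-3-ol | C=C(C)[C@@H](O)[C@H](OCOC)C=C | intermediate
12 | (1S,2R)-2-(methoxymethoxy)-1-[(2R)-2-methyloxiran-2-yl]but-3-en-1-ol | C1[C@@](C)(O1)[C@@H](O)[C@H](OCOC)C=C | intermediate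
13 | [(3S)-4,4-dimethoxy-5-(methoxymethoxy)-3-methylpentyl]magnesium bromide | COCOCC(OC)(OC)[C@@H](C)CC[Mg]Br | intermediate
14 | (3S,7R,8S,9R)-2,2-dimethoxy-1,9-bis(methoxymethoxy)-3,7-dimethylundec-10-ene-7,8-diol | COCOCC(OC)(OC)[C@@H](C)CCC[C@@](C)(O)[C@@H](O)[C@H](OCOC)C=C | intermediate
15 | ethyl but-2-ynoate | CC#CC(=O)OCC | starting material
16 | ethyl (2Z)-2-cuprio-3-methylpent-2-enoate (alkenylcopper adduct) | CCOC(=O)/C([Cu])=C(\C)CC | intermediate
17 | ethyl (2E)-3-methylpent-2-enoate | CCOC(=O)/C=C(\C)CC | intermediate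
18 | (2E)-3-methylpent-2-enoic acid | OC(=O)/C=C(\C)CC | intermediate
19 | (2E)-3-methylpent-2-enoic 2,4,6-trichlorobenzoic anhydride | O=C(OC(=O)/C=C(\C)CC)c1c(Cl)cc(Cl)cc1Cl | intermediate
20 | (3S,7R,8S,9R)-7-hydroxy-2,2-dimethoxy-1,9-bis(methoxymethoxy)-3,7-dimethylundec-10-en-8-yl (2E)-3-methylpent-2-enoate | COCOCC(OC)(OC)[C@@H](C)CCC[C@@](C)(O)[C@@H](OC(=O)/C=C(\C)CC)[C@H](OCOC)C=C | intermediate
21 | (3S,7R,8S,9R)-1,7,9-trihydroxy-2,2-dimethoxy-3,7-dimethylundec-10-en-8-yl (2E)-3-methylpent-2-enoate | OCC(OC)(OC)[C@@H](C)CCC[C@@](C)(O)[C@@H](OC(=O)/C=C(\C)CC)[C@H](O)C=C | intermediate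
22 | (3S,7R,8S,9R)-7,9-dihydroxy-2,2-dimethoxy-3,7-dimethyl-1-oxoundec-10-en-8-yl (2E)-3-methylpent-2-enoate | O=CC(OC)(OC)[C@@H](C)CCC[C@@](C)(O)[C@@H](OC(=O)/C=C(\C)CC)[C@H](O)C=C | intermediate
23 | 2-(bromomethyl)prop-2-enoic acid | C=C(CBr)C(=O)O | starting material
24 | 2-(bromomethyl)prop-2-enoyl chloride | C=C(CBr)C(=O)Cl | intermediate
25 | (3S,7R,8S,9R)-9-{[2-(bromomethyl)prop-2-enoyl]oxy}-7-hydroxy-2,2-dimethoxy-3,7-dimethyl-1-oxoundec-10-en-8-yl (2E)-3-methylpent-2-enoate | O=CC(OC)(OC)[C@@H](C)CCC[C@@](C)(O)[C@@H](OC(=O)/C=C(\C)CC)[C@H](OC(=O)C(=C)CBr)C=C | intermediate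
26 | (1S,2R,6S)-1-[(2R)-4-(bromomethyl)-5-oxo-2,5-dihydrofuran-2-yl]-2-hydroxy-7,7-dimethoxy-2,6-dimethyl-8-oxooctyl (2E)-3-methylpent-2-enoate | O=CC(OC)(OC)[C@@H](C)CCC[C@@](C)(O)[C@@H](OC(=O)/C=C(\C)CC)[C@@H]1OC(=O)C(CBr)=C1 | intermediate
27 | 4-O-trimethylsilyl ether of 28 | C=C1C(=O)O[C@@H]2[C@@H]1[C@H](O[Si](C)(C)C)C(OC)(OC)[C@@H](C)CCC[C@@](C)(O)[C@H]2OC(=O)/C=C(\C)CC | intermediate
28 | (3aS,4S,6S,10R,11S,11aR)-4,10-dihydroxy-5,5-dimethoxy-6,10-dimethyl-3-methylidene-2-oxododecahydrocyclodeca[b]furan-11-yl (2E)-3-methylpent-2-enoate | C=C1C(=O)O[C@@H]2[C@@H]1[C@H](O)C(OC)(OC)[C@@H](C)CCC[C@@](C)(O)[C@H]2OC(=O)/C=C(\C)CC | intermediate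
29 | (3aS,4S,6S,10R,11S,11aR)-4,10-dihydroxy-6,10-dimethyl-3-methylidene-2,5-dioxododecahydrocyclodeca[b]furan-11-yl (2E)-3-methylpent-2-enoate | C=C1C(=O)O[C@@H]2[C@@H]1[C@H](O)C(=O)[C@@H](C)CCC[C@@](C)(O)[C@H]2OC(=O)/C=C(\C)CC | target

**Step count and risks**
Total step count: 18. Longest linear sequence: 12 steps (1, 2, 3, 4, 8, 11, 12, 13, 15, 16, 17, 18).

Step 17 (the proposed new ring closure) is the most likely to fail: catalyst turnover at high dilution, the facial sense at C3a and the C4 configuration are all untested for this donor in a ring-closing setting. The fallback sets out from 26 and comes back at 28. The allylic bromide of 26 is converted with (Bu3Sn)2 and Pd2(dba)3 in THF (known zerovalent-palladium-catalysed stannylation of allylic halides) into the isolable allylstannane aldehyde F1. The ring is then closed without any low-valent metal by a Lewis-acid-promoted intramolecular allylstannane–aldehyde addition of the Keck/Marshall type (MgBr2·OEt2, CH2Cl2, −40 to 0 °C, 0.002 M), an open-transition-state SE2′ process that also produces the exocyclic methylene. If this gives the C4 epimer of 28, F2, the carbinol is inverted by a Mitsunobu reaction (chloroacetic acid, DIAD, PPh3) to the C4 chloroacetate F3, which thiourea/NaHCO3 in EtOH cleaves to 28.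

Step 16 is the second risk: ring-closing metathesis onto a 2-(bromomethyl)acrylate in a substrate carrying a free aldehyde and a tertiary alcohol may be slow or lose the bromide. The fallback sets out from 22 and comes back at 26. The C11a hydroxyl is acylated with 2-({[tert-butyl(dimethyl)silyl]oxy}methyl)prop-2-enoyl chloride and 2,6-lutidine to the silyloxymethyl acrylate F4. Ring-closing metathesis of this well-precedented acrylate class gives the silyloxymethyl butenolide F5, HF·pyridine gives the hydroxymethyl butenolide F6, and MsCl/2,4,6-collidine followed by LiBr in acetone installs the bromide to give 26.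

Step 13 is the third risk: the primary alcohol sits next to a quaternary ketal carbon, so the oxoammonium oxidation may be slow enough for the allylic secondary alcohol to compete. The fallback sets out from 21 and comes back at 22. Both non-tertiary hydroxyls are silylated (TESCl, imidazole, DMF) to the bis(triethylsilyl) ether F7. Swern conditions then oxidise the primary triethylsilyl ether directly to the aldehyde while the secondary silyl ether stays, giving the silyl-protected aldehyde F8, and HF·pyridine removes the remaining silyl group to give 22.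

**Further compounds**
F1 | step 17 | (1S,2R,6S)-2-hydroxy-7,7-dimethoxy-2,6-dimethyl-8-oxo-1-{(2R)-5-oxo-4-[(tributylstannyl)methyl]-2,5-dihydrofuran-2-yl}octyl (2E)-3-methylpent-2-enoate | O=CC(OC)(OC)[C@@H](C)CCC[C@@](C)(O)[C@@H](OC(=O)/C=C(\C)CC)[C@@H]1OC(=O)C(C[Sn](CCCC)(CCCC)CCCC)=C1
F2 | step 17 | (3aS,4R,6S,10R,11S,11aR)-4,10-dihydroxy-5,5-dimethoxy-6,10-dimethyl-3-methylidene-2-oxododecahydrocyclodeca[b]furan-11-yl (2E)-3-methylpent-2-enoate (C4 epimer of 28) | C=C1C(=O)O[C@@H]2[C@@H]1[C@@H](O)C(OC)(OC)[C@@H](C)CCC[C@@](C)(O)[C@H]2OC(=O)/C=C(\C)CC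
F3 | step 17 | (3aR,4S,6S,10R,11S,11aR)-4-[(chloroacetyl)oxy]-10-hydroxy-5,5-dimethoxy-6,10-dimethyl-3-methylidene-2-oxododecahydrocyclodeca[b]furan-11-yl (2E)-3-methylpent-2-enoate | C=C1C(=O)O[C@@H]2[C@@H]1[C@H](OC(=O)CCl)C(OC)(OC)[C@@H](C)CCC[C@@](C)(O)[C@H]2OC(=O)/C=C(\C)CC
F4 | step 16 | (3S,7R,8S,9R)-9-{[2-({[tert-butyl(dimethyl)silyl]oxy}methyl)prop-2-enoyl]oxy}-7-hydroxy-2,2-dimethoxy-3,7-dimethyl-1-oxoundec-10-en-8-yl (2E)-3-methylpent-2-enoate | O=CC(OC)(OC)[C@@H](C)CCC[C@@](C)(O)[C@@H](OC(=O)/C=C(\C)CC)[C@H](OC(=O)C(=C)CO[Si](C)(C)C(C)(C)C)C=C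
F5 | step 16 | (1S,2R,6S)-1-[(2R)-4-({[tert-butyl(dimethyl)silyl]oxy}methyl)-5-oxo-2,5-dihydrofuran-2-yl]-2-hydroxy-7,7-dimethoxy-2,6-dimethyl-8-oxooctyl (2E)-3-methylpent-2-enoate | O=CC(OC)(OC)[C@@H](C)CCC[C@@](C)(O)[C@@H](OC(=O)/C=C(\C)CC)[C@@H]1OC(=O)C(CO[Si](C)(C)C(C)(C)C)=C1
F6 | step 16 | (1S,2R,6S)-2-hydroxy-1-[(2R)-4-(hydroxymethyl)-5-oxo-2,5-dihydrofuran-2-yl]-7,7-dimethoxy-2,6-dimethyl-8-oxooctyl (2E)-3-methylpent-2-enoate | O=CC(OC)(OC)[C@@H](C)CCC[C@@](C)(O)[C@@H](OC(=O)/C=C(\C)CC)[C@@H]1OC(=O)C(CO)=C1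
F7 | step 13 | (3S,7R,8S,9R)-7-hydroxy-2,2-dimethoxy-3,7-dimethyl-1,9-bis[(triethylsilyl)oxy]undec-10-en-8-yl (2E)-3-methylpent-2-enoate | CC[Si](CC)(CC)OCC(OC)(OC)[C@@H](C)CCC[C@@](C)(O)[C@@H](OC(=O)/C=C(\C)CC)[C@H](O[Si](CC)(CC)CC)C=C
F8 | step 13 | (3S,7R,8S,9R)-7-hydroxy-2,2-dimethoxy-3,7-dimethyl-1-oxo-9-[(triethylsilyl)oxy]undec-10-en-8-yl (2E)-3-methylpent-2-enoate | O=CC(OC)(OC)[C@@H](C)CCC[C@@](C)(O)[C@@H](OC(=O)/C=C(\C)CC)[C@H](O[Si](CC)(CC)CC)C=C
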